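**Retrosynthetic overview**
- Feature: in ring A, C5–C8 read C–OH, C–OMe, C–OH, C–OMe, the pattern of two head-to-tail methoxyacetyl units; C2, C3, C4, C4a and C8a are the five carbons of a 6-aryl-4-hydroxy-2-pyrone.
- Last disconnections: the O3' benzyl ether, then O1–C2 of ring C (cyclodehydration of a 1,3-diketone; ring A is symmetric, so both ortho hydroxyls give the same flavone).
- Key disconnection C8–C8a: ring A by Claisen recyclisation of a 3-(2,4-dimethoxy-3-oxobutanoyl)-4-hydroxy-2-pyrone, the pyrone ring opening as ring A closes.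
- Precursor: C6–C7 by dianion acylation with a methoxyacetyl donor, C4a–C5 by C-acylation of the pyrone with methoxyacetic acid, and the pyrone by C2–C3 aroylation of ethyl acetoacetate dianion with benzylated methyl isovanillate, then lactonisation.
- Ring order: ring B bought; pyrone (temporary) first; ring A second; ring C last.

Key step: step 6

Remark on the chemistry: the target is achiral, so no stereocentre has to be set. The second methoxyacetyl unit is delivered from N,2-dimethoxy-N-methylacetamide, taken as purchasable, instead of methyl methoxyacetate, so that the new β-diketone is released only on quench.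

Step 1
Reactants: 1 methyl 3-hydroxy-4-methoxybenzoate
Product: 2 methyl 3-(benzyloxy)-4-methoxybenzoate
Conditions: BnBr, K2CO3, DMF, 60 °C
Reagents that add atoms: benzyl bromide, BrCc1ccccc1
Why: Williamson ether synthesis, in which the phenoxide formed by K2CO3 displaces bromide from benzyl bromide while the methyl ester stays inert, and the benzyl ether masks the only acidic proton of ring B for the strong-base steps that follow.

Step 2
Reactants: 2 methyl 3-(benzyloxy)-4-methoxybenzoate; 3 ethyl acetoacetate
Product: 4 ethyl 5-[3-(benzyloxy)-4-methoxyphenyl]-3,5-dioxopentanoate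
Conditions: 3 (2.2 equiv), LiN(iPr)2 (4.4 equiv), THF, 0 °C; then 2, 0 °C → rt; aq HCl
Reagents that add atoms: none
Why: Claisen condensation of a β-keto ester dianion, whose γ-carbon attacks the non-enolisable ester 2 and expels methoxide, while the second equivalent of dianion deprotonates the more acidic diketo ester as it forms and so prevents double addition.

Step 3
Reactants: 4 ethyl 5-[3-(benzyloxy)-4-methoxyphenyl]-3,5-dioxopentanoate
Product: 5 6-[3-(benzyloxy)-4-methoxyphenyl]-4-hydroxy-2H-pyran-2-one
Conditions: DBU, toluene, reflux; then aq HCl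
Reagents that add atoms: none
Why: Base-mediated lactonisation (intramolecular transesterification), in which the enol oxygen of the aryl ketone attacks the ethyl ester in a 6-exo-trig closure and ethoxide is lost, the product being held as the salt of the acidic 4-hydroxy-2-pyrone.

Step 4
Reactants: 5 6-[3-(benzyloxy)-4-methoxyphenyl]-4-hydroxy-2H-pyran-2-one; 6 methoxyacetic acid
Product: 8 6-[3-(benzyloxy)-4-methoxyphenyl]-4-hydroxy-3-(methoxyacetyl)-2H-pyran-2-one, via pyran-4-yl methoxyacetate 7 (not isolated)
Conditions: DCC, DMAP (0.3 equiv), toluene, rt → 90 °C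
Reagents that add atoms: none
Why: Steglich O-acylation of the 4-hydroxyl gives ester 7, and DMAP then carries the acyl group to C3, the only nucleophilic ring carbon, in a Fries-type O-to-C rearrangement driven by the hydrogen-bonded tricarbonyl enol of 8.

Step 5
Reactants: 8 6-[3-(benzyloxy)-4-methoxyphenyl]-4-hydroxy-3-(methoxyacetyl)-2H-pyran-2-one; 9 N,2-dimethoxy-N-methylacetamide
Product: 10 6-[3-(benzyloxy)-4-methoxyphenyl]-3-(2,4-dimethoxy-3-oxobutanoyl)-4-hydroxy-2H-pyran-2-one
Conditions: LiN(iPr)2 (2.2 equiv), THF, −78 → −30 °C; then 9 (1.3 equiv), −78 → 0 °C; cold 1 M HCl to pH 4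
Reagents that add atoms: none
Why: Acylation of a 1,3-dicarbonyl dianion by a Weinreb amide (Weinreb ketone synthesis), in which the second equivalent of base deprotonates the methoxymethylene carbon of the 3-acyl group, this carbanion adds to 9, and the chelated tetrahedral adduct lasts until the mild acid quench, so the new β-diketone never meets base and the product is not heated in acid, which would close the pyranopyrone.

Step 6
Reactants: 10 6-[3-(benzyloxy)-4-methoxyphenyl]-3-(2,4-dimethoxy-3-oxobutanoyl)-4-hydroxy-2H-pyran-2-one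
Product: 12 1-[3-(benzyloxy)-4-methoxyphenyl]-3-(2,4,6-trihydroxy-3,5-dimethoxyphenyl)propane-1,3-dione, via cyclohexane-1,3,5-trione tautomer 11 (not isolated)
Conditions: Mg(OMe)2 (8 equiv), degassed MeOH, reflux, Ar; then cold 1 M HCl
Reagents that add atoms: none
Why: Mg(OMe)2 converts the 3-acyl-4-hydroxypyrone and the β-diketone into magnesium chelates, and reversible deprotonation of the methoxymethyl ketone carbon (flavone C8) gives the terminal enolate, which adds to the lactone carbonyl (C8a); collapse of the adduct breaks the bond from the ring oxygen to C8a, releases that oxygen as the chelated enolate of the aroylacetyl chain, and trione 11 enolises to the phloroglucinol phenoxide, which makes the sequence irreversible. The closest known reaction type is the biomimetic polyketide Claisen (Dieckmann-type) recyclisation of 3-acyl-4-hydroxy-2-pyrones and pyranopyrones carrying a β-dicarbonyl chain to acylphloroglucinols under magnesium alkoxide, here applied to a chain with two α-methoxy groups. Ring A closes in a 6-(enolendo)-exo-trig mode, with the C7–C8 enolate double bond inside the new ring and the lactone C=O outside it. No stereocentre is created, and the racemic, enolisable methine C6 of 10 becomes an aromatic carbon. The step needs C-acylation at C8a to win over aldol closure of C8 onto C4 (an isocoumarin), over dehydrative closure of O4 onto the C7 ketone (a pyranopyrone) and over retro-Claisen loss of the terminal methoxyacetyl unit; chelation of O4 with the C5 carbonyl oxygen turns the chain towards C8a and keeps C4 an unreactive enolate carbon, the β-diketone is shielded as its magnesium enolate, and the basic medium withholds the acid that pyranone dehydration requires. Should methoxide open the lactone first, the resulting methyl ester is attacked by the same C8 enolate and gives the same product.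

Step 7
Reactants: 12 1-[3-(benzyloxy)-4-methoxyphenyl]-3-(2,4,6-trihydroxy-3,5-dimethoxyphenyl)propane-1,3-dione
Product: 14 2-[3-(benzyloxy)-4-methoxyphenyl]-5,7-dihydroxy-6,8-dimethoxy-4H-chromen-4-one, via 2-hydroxyflavanone hemiketal 13 (not isolated)
Conditions: H2SO4 (cat.), AcOH, 80 °C, Ar
Reagents that add atoms: none
Why: Acid-catalysed cyclodehydration of an ortho-hydroxyaryl 1,3-diketone (the closing stage of a Baker–Venkataraman flavone synthesis), in which an ortho hydroxyl adds to the aroyl ketone to give hemiketal 13 and water is lost to form the chromone; ring A of 12 is symmetric, so either hydroxyl and any Wessely–Moser equilibration give the same flavone, and partial loss of the benzyl group would only anticipate step 8.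

Step 8
Reactants: 14 2-[3-(benzyloxy)-4-methoxyphenyl]-5,7-dihydroxy-6,8-dimethoxy-4H-chromen-4-one
Product: 15 acerosin (5,7-dihydroxy-2-(3-hydroxy-4-methoxyphenyl)-6,8-dimethoxy-4H-chromen-4-one)
Conditions: H2 (1 atm), 10% Pd/C, EtOAc–MeOH, rt
Reagents that add atoms: none
Why: Catalytic hydrogenolysis of the benzyl aryl ether over Pd/C frees O3' under neutral conditions that leave the aryl methyl ethers intact and reduce the conjugated chromone C2–C3 double bond far more slowly at 1 atm.

**Compound list**
1 | methyl 3-hydroxy-4-methoxybenzoate | COC(=O)c1ccc(OC)c(O)c1 | starting material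
2 | methyl 3-(benzyloxy)-4-methoxybenzoate | COC(=O)c1ccc(OC)c(OCc2ccccc2)c1 | intermediate
3 | ethyl acetoacetate | CCOC(=O)CC(C)=O | starting material
4 | ethyl 5-[3-(benzyloxy)-4-methoxyphenyl]-3,5-dioxopentanoate | CCOC(=O)CC(=O)CC(=O)c1ccc(OC)c(OCc2ccccc2)c1 | intermediate
5 | 6-[3-(benzyloxy)-4-methoxyphenyl]-4-hydroxy-2H-pyran-2-one | O=c1cc(O)cc(-c2ccc(OC)c(OCc3ccccc3)c2)o1 | intermediate
6 | methoxyacetic acid | COCC(=O)O | starting material
7 | 6-[3-(benzyloxy)-4-methoxyphenyl]-2-oxo-2H-pyran-4-yl methoxyacetate (not isolated) | COCC(=O)Oc1cc(-c2ccc(OC)c(OCc3ccccc3)c2)oc(=O)c1 | intermediate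
8 | 6-[3-(benzyloxy)-4-methoxyphenyl]-4-hydroxy-3-(methoxyacetyl)-2H-pyran-2-one | COCC(=O)c1c(O)cc(-c2ccc(OC)c(OCc3ccccc3)c2)oc1=O | intermediate
9 | N,2-dimethoxy-N-methylacetamide | COCC(=O)N(C)OC | starting material
10 | 6-[3-(benzyloxy)-4-methoxyphenyl]-3-(2,4-dimethoxy-3-oxobutanoyl)-4-hydroxy-2H-pyran-2-one (racemic at the enolisable side-chain methine) | COCC(=O)C(OC)C(=O)c1c(O)cc(-c2ccc(OC)c(OCc3ccccc3)c2)oc1=O | intermediate
11 | 2-{3-[3-(benzyloxy)-4-methoxyphenyl]-3-oxopropanoyl}-4,6-dimethoxycyclohexane-1,3,5-trione (mixture of stereoisomers and tautomers, not isolated) | COC1C(=O)C(OC)C(=O)C(C(=O)CC(=O)c2ccc(OC)c(OCc3ccccc3)c2)C1=O | intermediate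
12 | 1-[3-(benzyloxy)-4-methoxyphenyl]-3-(2,4,6-trihydroxy-3,5-dimethoxyphenyl)propane-1,3-dione | COc1ccc(C(=O)CC(=O)c2c(O)c(OC)c(O)c(OC)c2O)cc1OCc1ccccc1 | intermediate
13 | 2-[3-(benzyloxy)-4-methoxyphenyl]-2,5,7-trihydroxy-6,8-dimethoxy-2,3-dihydro-4H-chromen-4-one (racemic, not isolated) | COc1ccc(C2(O)CC(=O)c3c(O)c(OC)c(O)c(OC)c3O2)cc1OCc1ccccc1 | intermediate
14 | 2-[3-(benzyloxy)-4-methoxyphenyl]-5,7-dihydroxy-6,8-dimethoxy-4H-chromen-4-one | COc1ccc(-c2cc(=O)c3c(O)c(OC)c(O)c(OC)c3o2)cc1OCc1ccccc1 | intermediate
15 | acerosin, 5,7-dihydroxy-2-(3-hydroxy-4-methoxyphenyl)-6,8-dimethoxy-4H-chromen-4-one | COc1ccc(-c2cc(=O)c3c(O)c(OC)c(O)c(OC)c3o2)cc1O | target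

**Total step count:** 8
**Longest linear sequence:** 8 steps (1 → 15)

**Steps most likely to fail**

Step 6. The terminal enolate at C8 may form too slowly under alkoxide, so that the chain is cut by retro-Claisen cleavage, or the closure may take the aldol course onto C4. The fallback gives up the recyclisation and builds ring A from a bought phloroglucinol. It sets out from 2 and returns at 14.
- Claisen condensation of 2 with commercial 1-[2-hydroxy-4,6-bis(methoxymethoxy)phenyl]ethanone (LiN(SiMe3)2, THF, −78 °C → rt) should give 1-[3-(benzyloxy)-4-methoxyphenyl]-3-[2-hydroxy-4,6-bis(methoxymethoxy)phenyl]propane-1,3-dione F1.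
- Aqueous HCl in AcOH at 60 °C should close the chromone and remove both methoxymethyl groups, giving 2-[3-(benzyloxy)-4-methoxyphenyl]-5,7-dihydroxy-4H-chromen-4-one F2.
- Br2 (2.1 equiv) in AcOH should brominate the two activated positions of the phloroglucinol ring, giving 2-[3-(benzyloxy)-4-methoxyphenyl]-6,8-dibromo-5,7-dihydroxy-4H-chromen-4-one F3.
- Copper-mediated methoxylation (NaOMe, CuBr, DMF–MeOH, 110 °C), an Ullmann-type exchange known for 6,8-dibromo-5,7-dihydroxyflavones, should then deliver 14, which goes on to step 8.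

Step 5. Proton transfer from the amide to the dianion, or slow addition of the hindered α-methoxy carbanion, may return 8 unchanged. The fallback replaces acylation by aldol addition and oxidation. It sets out from 8 and returns at 10.
- The same dianion (LiN(iPr)2, 2.2 equiv, THF, −78 °C) is treated with freshly distilled methoxyacetaldehyde, which adds faster than it enolises, to give 6-[3-(benzyloxy)-4-methoxyphenyl]-4-hydroxy-3-(3-hydroxy-2,4-dimethoxybutanoyl)-2H-pyran-2-one F4 as a mixture of diastereomers.
- Oxidation of the secondary alcohol with 2-iodoxybenzoic acid in EtOAc at 70 °C should give 10; the stereocentres of F4 disappear in the key step.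

Step 2. The electron-rich ester may react slowly while the dianion is used up by proton exchange, leaving the aroylation incomplete. The fallback reverses the order of bond formation. It sets out from 2 and returns at 5, bypassing steps 2 and 3.
- Claisen condensation of 2 with acetone (NaH, THF, reflux) should give 1-[3-(benzyloxy)-4-methoxyphenyl]butane-1,3-dione F5.
- Its dianion (LiN(iPr)2, 2.2 equiv, THF, 0 °C) is carboxylated at the methyl terminus with CO2, a non-enolisable and highly reactive electrophile, to give 5-[3-(benzyloxy)-4-methoxyphenyl]-3,5-dioxopentanoic acid F6.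
- Ac2O at rt should cyclodehydrate F6 to pyrone 5.

**Further compounds**
F1 | step 6 | 1-[3-(benzyloxy)-4-methoxyphenyl]-3-[2-hydroxy-4,6-bis(methoxymethoxy)phenyl]propane-1,3-dione | COCOc1cc(O)c(C(=O)CC(=O)c2ccc(OC)c(OCc3ccccc3)c2)c(OCOC)c1
F2 | step 6 | 2-[3-(benzyloxy)-4-methoxyphenyl]-5,7-dihydroxy-4H-chromen-4-one | COc1ccc(-c2cc(=O)c3c(O)cc(O)cc3o2)cc1OCc1ccccc1
F3 | step 6 | 2-[3-(benzyloxy)-4-methoxyphenyl]-6,8-dibromo-5,7-dihydroxy-4H-chromen-4-one | COc1ccc(-c2cc(=O)c3c(O)c(Br)c(O)c(Br)c3o2)cc1OCc1ccccc1
F4 | step 5 | 6-[3-(benzyloxy)-4-methoxyphenyl]-4-hydroxy-3-(3-hydroxy-2,4-dimethoxybutanoyl)-2H-pyran-2-one (mixture of diastereomers) | COCC(O)C(OC)C(=O)c1c(O)cc(-c2ccc(OC)c(OCc3ccccc3)c2)oc1=O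
F5 | step 2 | 1-[3-(benzyloxy)-4-methoxyphenyl]butane-1,3-dione | CC(=O)CC(=O)c1ccc(OC)c(OCc2ccccc2)c1
F6 | step 2 | 5-[3-(benzyloxy)-4-methoxyphenyl]-3,5-dioxopentanoic acid | OC(=O)CC(=O)CC(=O)c1ccc(OC)c(OCc2ccccc2)c1
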